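**Retrosynthetic overview**
1. The target is eudesma-3,11(13)-dien-12-oic acid carrying a (Z)-p-coumarate on C15. The last C–C bond made is C4–C15, by a Pd/Cu Stille-type coupling of a ring-A alkenyl iodide (acid masked as a silyl ester) with (tributylstannyl)methyl (Z)-4-silyloxycinnamate; one desilylation then gives the target.
2. Enabling feature: C4 is an sp2 carbon of the ring-A alkene C3=C4, and its only exocyclic substituent, C15, is a methylene bound to the ester oxygen. C4 can therefore be an alkenyl iodide and C15 an α-acyloxy alkyl–tin unit whose oxygen promotes Sn-to-Cu-to-Pd transfer, so the finished Z-enoate is carried in untouched.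
3. Decalin half: ring B comes from (+)-dihydrocarvone (C7). Ring A is closed second, by auxiliary-controlled Michael addition to methyl vinyl ketone (C10) and aldol condensation. α-Iodination at C4, Luche reduction and a diazene-mediated reductive transposition then move the alkene to C3=C4, set 5α-H and leave the iodide on C4; the isopropenyl group is oxidised to the acrylic acid (SeO2/MnO2, then NaClO2).
4. Ester half: (tributylstannyl)methanol → bromoacetate → diphenyl phosphonoacetate → Z-selective Horner–Wadsworth–Emmons reaction with 4-silyloxybenzaldehyde (the arene is bought).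
5. Ring order: ring B (chiral pool), then ring A (Robinson annulation); no ring is formed in or after the key step.

Key step: step 12

Remark on the chemistry: eudesmane numbering is used (ring A = C1–C5 and C10, ring B = C5–C10, C14 = methyl on C10, C15 = carbon on C4, C11–C13 = side chain on C7); commercial (+)-dihydrocarvone is a C2-epimer mixture, which is irrelevant because C2 becomes planar in step 1, and (tributylstannyl)methanol is taken as a catalogue reagent.

**Route**

Step 1
Reactants: 1 (+)-dihydrocarvone; 2 (R)-1-phenylethylamine; 3 methyl vinyl ketone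
Product: 6 (2S,5R)-2-methyl-2-(3-oxobutyl)-5-(prop-1-en-2-yl)cyclohexan-1-one, via ketimine 4 (not isolated), via Michael adduct imine 5 (not isolated)
Conditions: (a) 2, TsOH (cat.), toluene, reflux, water separator; (b) 3, THF, 40 °C; (c) 10% aq. AcOH, 23 °C
Reagents that add atoms: water (O)
Why: Asymmetric Michael addition of a chiral imine (first stage of a Robinson annulation): the more substituted secondary enamine tautomer of 4 adds to the enone through a compact aza-ene-like transition state on the face away from the phenyl group of the auxiliary, which should set the quaternary C10 with its methyl cis to the C7 isopropenyl group before hydrolysis returns the amine.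

Step 2
Reactants: 6 (2S,5R)-2-methyl-2-(3-oxobutyl)-5-(prop-1-en-2-yl)cyclohexan-1-one
Product: 7 15-nor-eudesma-4,11-dien-3-one
Conditions: NaOMe, MeOH, 23 → 60 °C
Reagents that add atoms: none
Why: Intramolecular aldol condensation (second stage of the Robinson annulation) closes ring A between C4 and C5 and dehydrates to the conjugated enone without touching a stereocentre.

Step 3
Reactants: 7 15-nor-eudesma-4,11-dien-3-one
Product: 8 4-iodo-15-nor-eudesma-4,11-dien-3-one
Conditions: I2, pyridine–CH2Cl2 (1:1), DMAP (cat.), 23 °C, dark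
Reagents that add atoms: iodine, II
Why: α-Iodination of a cyclic enone with iodine–pyridine (addition–elimination across C4=C5) should put the halogen on C4, the carbon that will later carry C15, and spare the isolated isopropenyl group.

Step 4
Reactants: 8 4-iodo-15-nor-eudesma-4,11-dien-3-one
Product: 9 4-iodo-15-nor-eudesma-4,11-dien-3β-ol
Conditions: NaBH4, CeCl3·7H2O, MeOH, −40 → 0 °C
Reagents that add atoms: none
Why: Luche reduction is 1,2-selective and should deliver hydride axially from the α face, opposite the angular C10 methyl, so that the pseudo-equatorial 3β-alcohol is formed.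

Step 5
Reactants: 9 4-iodo-15-nor-eudesma-4,11-dien-3β-ol
Product: 13 4-iodo-15-nor-5α-eudesma-3,11-diene, via Mitsunobu hydrazone adduct 10 (not isolated), via N-allyl sulfonylhydrazine 11 (not isolated), via allylic diazene 12 (not isolated)
Conditions: N′-isopropylidene-2-nitrobenzenesulfonohydrazide, PPh3, diethyl azodicarboxylate, THF, 0 → 23 °C; then CF3CH2OH–H2O (1:1), 23 °C
Reagents that add atoms: none
Why: Reductive 1,3-transposition of an allylic alcohol through a monoalkyl diazene: the Mitsunobu reaction inverts C3, hydrolysis of the hydrazone and loss of arenesulfinic acid give the 3α-diazene, and its retro-ene loss of N2 should pass hydrogen suprafacially to the α face of C5 (trans ring fusion) while the double bond moves to C3=C4, which turns C4 into an alkenyl iodide.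

Step 6
Reactants: 13 4-iodo-15-nor-5α-eudesma-3,11-diene
Product: 15 4-iodo-15-nor-5α-eudesma-3,11(13)-dien-12-al, via allylic alcohol 14 (not isolated)
Conditions: SeO2 (0.5 equiv), t-BuOOH, CH2Cl2, 23 °C; then MnO2, CH2Cl2, 23 °C
Reagents that add atoms: selenium dioxide, O=[Se]=O (oxygen carrier), reoxidised by tert-butyl hydroperoxide, CC(C)(C)OO
Why: SeO2/t-BuOOH allylic oxidation (ene reaction then [2,3]-sigmatropic shift) should attack the methyl group of the electron-rich 1,1-disubstituted alkene in preference to the allylic positions of the deactivated iodoalkene, and MnO2 converges alcohol 14 on the enal.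

Step 7
Reactants: 15 4-iodo-15-nor-5α-eudesma-3,11(13)-dien-12-al
Product: 16 4-iodo-15-nor-5α-eudesma-3,11(13)-dien-12-oic acid
Conditions: NaClO2, NaH2PO4, 2-methyl-2-butene, t-BuOH–H2O, 0 → 23 °C
Reagents that add atoms: sodium chlorite, [Na+].[O-]Cl=O
Why: Pinnick oxidation should convert the enal into the acid without touching the alkenyl iodide, the hypochlorous acid being scavenged by 2-methyl-2-butene.

Step 8
Reactants: 16 4-iodo-15-nor-5α-eudesma-3,11(13)-dien-12-oic acid
Product: 17 triisopropylsilyl 4-iodo-15-nor-5α-eudesma-3,11(13)-dien-12-oate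
Conditions: i-Pr3SiCl, imidazole, CH2Cl2, 0 → 23 °C
Reagents that add atoms: triisopropylsilyl chloride, CC(C)[Si](Cl)(C(C)C)C(C)C
Why: Silyl ester formation masks the acid for the coupling with a group that is removed by the same fluoride treatment as the phenol silyl ether.

Step 9
Reactants: 18 (tributylstannyl)methanol; 19 bromoacetyl bromide
Product: 20 (tributylstannyl)methyl bromoacetate
Conditions: pyridine, CH2Cl2, 0 °C
Reagents that add atoms: none
Why: Acylation of a primary alcohol by an acyl bromide, to which the C–Sn bond is inert.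

Step 10
Reactants: 20 (tributylstannyl)methyl bromoacetate; 21 diphenyl phosphite
Product: 22 (tributylstannyl)methyl (diphenoxyphosphoryl)acetate
Conditions: Et3N, CH2Cl2, 0 → 23 °C
Reagents that add atoms: none
Why: Michaelis–Becker reaction, in which the amine-generated phosphite anion displaces the activated α-bromide to give the diaryl phosphonoacetate.

Step 11
Reactants: 22 (tributylstannyl)methyl (diphenoxyphosphoryl)acetate; 23 4-(tert-butyldimethylsilyloxy)benzaldehyde
Product: 24 (tributylstannyl)methyl (Z)-3-[4-(tert-butyldimethylsilyloxy)phenyl]prop-2-enoate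
Conditions: NaH, THF, −78 °C; then 23, −78 → −20 °C, dark
Reagents that add atoms: none
Why: Horner–Wadsworth–Emmons olefination with a diaryl phosphonoacetate: the electron-poor aryloxy groups make collapse of the oxaphosphetane faster than equilibration of the adducts, so the kinetic Z-enoate should be obtained at low temperature.

Step 12
Reactants: 17 triisopropylsilyl 4-iodo-15-nor-5α-eudesma-3,11(13)-dien-12-oate; 24 (tributylstannyl)methyl (Z)-3-[4-(tert-butyldimethylsilyloxy)phenyl]prop-2-enoate
Product: 25 triisopropylsilyl 15-[(Z)-4-(tert-butyldimethylsilyloxy)cinnamoyloxy]-5α-eudesma-3,11(13)-dien-12-oate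
Conditions: Pd2(dba)3 (5 mol %), AsPh3 (40 mol %), copper thiophene-2-carboxylate Cu(O2CC4H3S) (1.5 equiv), NMP, 23 → 40 °C, argon, dark
Reagents that add atoms: none
Why: Copper-assisted Stille coupling: zerovalent palladium inserts into the C4–I bond of 17, the monovalent copper carboxylate takes the acyloxymethyl group from tin (the α-oxygen polarises the C–Sn bond and the ester carbonyl can chelate, so this sp3 group and not butyl is transferred), and transmetalation to palladium followed by reductive elimination forms the C4–C15 bond. The closest known reactions are the Pd/Cu couplings of α-acyloxyalkyl tributylstannanes with alkenyl iodides and the Stille hydroxymethylation of alkenyl electrophiles with (tributylstannyl)methanol. No ring is closed and no stereocentre is formed; C5, C7 and C10 are spectators and the position of the C3=C4 alkene is fixed by the iodide. The selectivities needed are transfer of the CH2O-acyl group over butyl, secured by the α-acyloxy group and the copper carboxylate; retention of the Z-enoate, secured by a polar, radical-free mechanism run in the dark near room temperature with the weakly nucleophilic AsPh3 in place of a phosphine; and no reaction at the acrylate or at the allylic ester of the product, favoured by the low temperature and the absence of base. In this one operation the whole oxygenated C15 arm with its complete Z-coumarate is attached, so that only desilylation remains.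

Step 13
Reactants: 25 triisopropylsilyl 15-[(Z)-4-(tert-butyldimethylsilyloxy)cinnamoyloxy]-5α-eudesma-3,11(13)-dien-12-oate
Product: 26 15-[(Z)-4-hydroxycinnamoyloxy]-5α-eudesma-3,11(13)-dien-12-oic acid
Conditions: Bu4NF (3 equiv), AcOH (3 equiv), THF, 0 °C, dark
Reagents that add atoms: none
Why: Fluoride should cleave the aryl silyl ether and the silyl ester in one operation, and the acetic acid buffer keeps phenoxide and hydroxide out of solution so that the Z-enoate and the allylic ester survive.

**Compound list**
1 | (+)-dihydrocarvone, (2R,5R)-2-methyl-5-(prop-1-en-2-yl)cyclohexan-1-one | C[C@@H]1CC[C@H](CC1=O)C(C)=C | starting material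
2 | (R)-1-phenylethylamine | C[C@@H](N)c1ccccc1 | starting material
3 | methyl vinyl ketone (but-3-en-2-one) | CC(=O)C=C | starting material
4 | (R)-1-phenylethyl ketimine of dihydrocarvone | C[C@@H]1CC[C@H](CC1=N[C@H](C)c2ccccc2)C(C)=C | intermediate
5 | (R)-1-phenylethyl imine of (2S,5R)-2-methyl-2-(3-oxobutyl)-5-(prop-1-en-2-yl)cyclohexanone | CC(=C)[C@@H]1CC[C@@](C)(CCC(C)=O)C(=N[C@H](C)c2ccccc2)C1 | intermediate
6 | (2S,5R)-2-methyl-2-(3-oxobutyl)-5-(prop-1-en-2-yl)cyclohexan-1-one | CC(=C)[C@@H]1CC[C@@](C)(CCC(C)=O)C(=O)C1 | intermediate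
7 | 15-nor-eudesma-4,11-dien-3-one, (4aS,7R)-4a-methyl-7-(prop-1-en-2-yl)-4,4a,5,6,7,8-hexahydronaphthalen-2(3H)-one | CC(=C)[C@@H]1CC[C@@]2(C)CCC(=O)C=C2C1 | intermediate
8 | 4-iodo-15-nor-eudesma-4,11-dien-3-one, (4aS,7R)-1-iodo-4a-methyl-7-(prop-1-en-2-yl)-4,4a,5,6,7,8-hexahydronaphthalen-2(3H)-one | CC(=C)[C@@H]1CC[C@@]2(C)CCC(=O)C(I)=C2C1 | intermediate
9 | 4-iodo-15-nor-eudesma-4,11-dien-3β-ol (3S; OH cis to the C10 methyl) | CC(=C)[C@@H]1CC[C@@]2(C)CC[C@H](O)C(I)=C2C1 | intermediate
10 | 3α-[N-(2-nitrobenzenesulfonyl)-N′-isopropylidenehydrazino]-4-iodo-15-nor-eudesma-4,11-diene | CC(=C)[C@@H]1CC[C@@]2(C)CC[C@@H](N(N=C(C)C)S(=O)(=O)c3ccccc3[N+](=O)[O-])C(I)=C2C1 | intermediate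
11 | 3α-[N-(2-nitrobenzenesulfonyl)hydrazino]-4-iodo-15-nor-eudesma-4,11-diene | CC(=C)[C@@H]1CC[C@@]2(C)CC[C@@H](N(N)S(=O)(=O)c3ccccc3[N+](=O)[O-])C(I)=C2C1 | intermediate
12 | 3α-diazenyl-4-iodo-15-nor-eudesma-4,11-diene | CC(=C)[C@@H]1CC[C@@]2(C)CC[C@@H](N=N)C(I)=C2C1 | intermediate
13 | 4-iodo-15-nor-5α-eudesma-3,11-diene (5α-H, 7β-isopropenyl, 10β-methyl) | CC(=C)[C@@H]1CC[C@@]2(C)CCC=C(I)[C@@H]2C1 | intermediate
14 | 4-iodo-15-nor-5α-eudesma-3,11(13)-dien-12-ol | OCC(=C)[C@@H]1CC[C@@]2(C)CCC=C(I)[C@@H]2C1 | intermediate
15 | 4-iodo-15-nor-5α-eudesma-3,11(13)-dien-12-al | O=CC(=C)[C@@H]1CC[C@@]2(C)CCC=C(I)[C@@H]2C1 | intermediate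
16 | 4-iodo-15-nor-5α-eudesma-3,11(13)-dien-12-oic acid | OC(=O)C(=C)[C@@H]1CC[C@@]2(C)CCC=C(I)[C@@H]2C1 | intermediate
17 | triisopropylsilyl 4-iodo-15-nor-5α-eudesma-3,11(13)-dien-12-oate | CC(C)[Si](OC(=O)C(=C)[C@@H]1CC[C@@]2(C)CCC=C(I)[C@@H]2C1)(C(C)C)C(C)C | intermediate
18 | (tributylstannyl)methanol | CCCC[Sn](CCCC)(CCCC)CO | starting material
19 | bromoacetyl bromide | BrCC(Br)=O | starting material
20 | (tributylstannyl)methyl bromoacetate | CCCC[Sn](CCCC)(CCCC)COC(=O)CBr | intermediate
21 | diphenyl phosphite | O=[PH](Oc1ccccc1)Oc1ccccc1 | starting material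
22 | (tributylstannyl)methyl (diphenoxyphosphoryl)acetate | CCCC[Sn](CCCC)(CCCC)COC(=O)CP(=O)(Oc1ccccc1)Oc1ccccc1 | intermediate
23 | 4-(tert-butyldimethylsilyloxy)benzaldehyde | CC(C)(C)[Si](C)(C)Oc1ccc(C=O)cc1 | starting material
24 | (tributylstannyl)methyl (Z)-3-[4-(tert-butyldimethylsilyloxy)phenyl]prop-2-enoate | CCCC[Sn](CCCC)(CCCC)COC(=O)/C=C\c1ccc(O[Si](C)(C)C(C)(C)C)cc1 | intermediate
25 | triisopropylsilyl 15-[(Z)-4-(tert-butyldimethylsilyloxy)cinnamoyloxy]-5α-eudesma-3,11(13)-dien-12-oate | C=C(C(=O)O[Si](C(C)C)(C(C)C)C(C)C)[C@@H]1CC[C@@]2(C)CCC=C(COC(=O)/C=C\c3ccc(O[Si](C)(C)C(C)(C)C)cc3)[C@@H]2C1 | intermediate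
26 | 15-[(Z)-4-hydroxycinnamoyloxy]-5α-eudesma-3,11(13)-dien-12-oic acid (5R,7R,10R) | C=C(C(=O)O)[C@@H]1CC[C@@]2(C)CCC=C(COC(=O)/C=C\c3ccc(O)cc3)[C@@H]2C1 | target

**Step count and risks**
Total steps: 13. Longest linear sequence: 10 (steps 1–8, 12, 13); the stannane branch is steps 9–11.

Steps most likely to fail:

1. Step 3 (α-iodination). The addition–elimination may stall because the β-carbon C5 is fully substituted and flanked by the quaternary C10, so conversion may stay low or the isolated alkene may be attacked during a long exposure to iodine. Fallback, from 7 back to 8: 7 is condensed with pyrrolidine (benzene, reflux, water separator) to the 3-(pyrrolidin-1-yl)-15-nor-eudesma-3,5,11-triene F1. This dienamine is iodinated at its nucleophilic C4 with N-iodosuccinimide (THF, −78 °C), then hydrolysed and reconjugated with aqueous NaOAc–AcOH to give 8. The halogen then enters by electrophilic substitution at the α-carbon of a dienamine, a path known for halogenation of 4-en-3-one dienamines, and not by attack at the hindered β-carbon.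

2. Step 5 (reductive transposition). The Mitsunobu displacement may fail through shielding of C3 by the neighbouring iodine, through SN2′ attack or through elimination to a diene, and hydrogen would then not be delivered to C5. Fallback, from 7 back to 13, which sets C5 by dissolving-metal reduction and moves the oxygen by a 1,2-carbonyl transposition: reduction of 7 with Li in NH3–THF (t-BuOH, −78 °C) and trapping of the regiodefined C3–C4 enolate with PhSSPh should give the trans-fused 4-(phenylthio)-15-nor-5α-eudesm-11-en-3-one F2. NaBH4 reduces it to the hydroxy sulfide F3. Dehydration towards the sulfur-bearing carbon with bis[α,α-bis(trifluoromethyl)benzyloxy]diphenylsulfurane in CH2Cl2 gives the vinyl sulfide F4. HgCl2/CaCO3 in aqueous MeCN hydrolyses it to 15-nor-5α-eudesm-11-en-4-one F5. 2,4,6-Triisopropylbenzenesulfonyl hydrazide gives the hydrazone F6, and a Shapiro reaction (n-BuLi, THF, −78 → 0 °C, then I2), which forms the vinyl anion towards the methylene C3, gives 13.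

3. Step 12 (key coupling). Transfer of the sp3 carbon from tin may be slow, which would open the way to butyl transfer, loss of iodine by protonation or Z-to-E isomerisation of the enoate during a long reaction. Fallback, from 17 and 18 back to 25: Stille hydroxymethylation of 17 with 18 (Pd(PPh3)4, LiCl, dioxane, 90 °C) gives the allylic alcohol triisopropylsilyl 15-hydroxy-5α-eudesma-3,11(13)-dien-12-oate F7. Bromoacetyl bromide 19 and pyridine give the bromoacetate F8, diphenyl phosphite 21 and Et3N give the phosphonoacetate F9, and Z-selective Horner–Wadsworth–Emmons reaction with aldehyde 23 (NaH, THF, −78 °C) gives 25. The C4–C15 bond is then made with the small hydroxymethyl stannane, and the Z-enoate is built afterwards on the assembled skeleton.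

**Further compounds**
F1 | step 3 | 3-(pyrrolidin-1-yl)-15-nor-eudesma-3,5,11-triene | CC(=C)[C@@H]1CC[C@@]2(C)CCC(N3CCCC3)=CC2=C1
F2 | step 5 | 4-(phenylthio)-15-nor-5α-eudesm-11-en-3-one (C4 epimers) | CC(=C)[C@@H]1CC[C@@]2(C)CCC(=O)C(Sc3ccccc3)[C@@H]2C1
F3 | step 5 | 4-(phenylthio)-15-nor-5α-eudesm-11-en-3-ol (C3 and C4 epimers) | CC(=C)[C@@H]1CC[C@@]2(C)CCC(O)C(Sc3ccccc3)[C@@H]2C1
F4 | step 5 | 4-(phenylthio)-15-nor-5α-eudesma-3,11-diene | CC(=C)[C@@H]1CC[C@@]2(C)CCC=C(Sc3ccccc3)[C@@H]2C1
F5 | step 5 | 15-nor-5α-eudesm-11-en-4-one | CC(=C)[C@@H]1CC[C@@]2(C)CCCC(=O)[C@@H]2C1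
F6 | step 5 | 2,4,6-triisopropylbenzenesulfonylhydrazone of 15-nor-5α-eudesm-11-en-4-one | CC(=C)[C@@H]1CC[C@@]2(C)CCCC(=NNS(=O)(=O)c3c(C(C)C)cc(C(C)C)cc3C(C)C)[C@@H]2C1
F7 | step 12 | triisopropylsilyl 15-hydroxy-5α-eudesma-3,11(13)-dien-12-oate | C=C(C(=O)O[Si](C(C)C)(C(C)C)C(C)C)[C@@H]1CC[C@@]2(C)CCC=C(CO)[C@@H]2C1
F8 | step 12 | triisopropylsilyl 15-(bromoacetoxy)-5α-eudesma-3,11(13)-dien-12-oate | C=C(C(=O)O[Si](C(C)C)(C(C)C)C(C)C)[C@@H]1CC[C@@]2(C)CCC=C(COC(=O)CBr)[C@@H]2C1
F9 | step 12 | triisopropylsilyl 15-[(diphenoxyphosphoryl)acetoxy]-5α-eudesma-3,11(13)-dien-12-oate | C=C(C(=O)O[Si](C(C)C)(C(C)C)C(C)C)[C@@H]1CC[C@@]2(C)CCC=C(COC(=O)CP(=O)(Oc3ccccc3)Oc3ccccc3)[C@@H]2C1
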